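Ring A, numbered from its CH2OH-bearing carbon (benzyl on carbon 2), is disconnected at two bonds, between carbons 2 and 3 and between carbons 1 and 6. The key step exploits the adjacent oxygenated carbons 4 and 5 of ring A with their neighbours 3 and 6, a latent 2,3-dimethoxybutadiene, and carbons 1 and 2 with their one-carbon arms, a latent but-2-ynoate. One thermal [4+2] cycloaddition assembles ring A as a cyclohexa-1,4-diene that already carries the benzyl link to ring B and the ester that becomes CH2OH; dehydrogenation, one bromination, reduction and demethylation finish. The precursor is a methyl 4-arylbut-2-ynoate bearing the complete 2,3-dibromo-4,5-dimethoxyphenyl ring B, made by copper-catalysed benzylation of methyl propiolate.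

Key step: step 6

Remark: ring A carries CH2OH on carbon 1, the benzyl group on carbon 2, Br on carbon 3, oxygen on carbons 4 and 5 and H on carbon 6. Ring B is numbered from its CH2-bearing carbon as carbon 1 (Br on carbons 2 and 3, oxygen on carbons 4 and 5, H on carbon 6). The target has no stereocentre and no double-bond isomerism, so no configuration has to be set.

Step 1
Reactants: 1 5-bromovanillin (3-bromo-4-hydroxy-5-methoxybenzaldehyde)
Product: 2 5,6-dibromovanillin (2,3-dibromo-4-hydroxy-5-methoxybenzaldehyde)
Conditions: Br2 (1.1 equiv), Fe powder (cat.), NaOAc, AcOH, rt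
Reagents that add atoms: bromine, BrBr
Why: Electrophilic aromatic bromination (Br2 activated by FeBr3 formed from the iron): with both ortho positions and the para position of the phenol occupied, the methoxy group should direct the incoming bromine to its para position, next to the bromine already present, which fixes the 2,3-dibromo-4,5-dioxygenated pattern of ring B.

Step 2
Reactants: 2 5,6-dibromovanillin
Product: 3 2,3-dibromo-4,5-dimethoxybenzaldehyde
Conditions: MeI, K2CO3, DMF, rt
Reagents that add atoms: iodomethane, CI
Why: Williamson ether synthesis, in which the acidic, doubly ortho-substituted phenoxide is methylated by SN2 attack on iodomethane while the aldehyde, having no α-hydrogen, is inert to carbonate.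

Step 3
Reactants: 3 2,3-dibromo-4,5-dimethoxybenzaldehyde
Product: 4 (2,3-dibromo-4,5-dimethoxyphenyl)methanol
Conditions: NaBH4, MeOH–THF, 0 °C
Reagents that add atoms: none
Why: Hydride reduction of the aldehyde with NaBH4 is chemoselective and leaves both aryl bromides and the ethers untouched.

Step 4
Reactants: 4 (2,3-dibromo-4,5-dimethoxyphenyl)methanol
Product: 5 2,3-dibromo-1-(bromomethyl)-4,5-dimethoxybenzene
Conditions: PBr3 (0.4 equiv), CH2Cl2, 0 °C to rt
Reagents that add atoms: phosphorus tribromide, BrP(Br)Br
Why: The benzylic alcohol is converted into the bromide through its phosphite ester and SN2 displacement by bromide (PBr3 bromination), under conditions too mild to cleave aryl methyl ethers.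

Step 5
Reactants: 5 2,3-dibromo-1-(bromomethyl)-4,5-dimethoxybenzene; 6 methyl propiolate
Product: 7 methyl 4-(2,3-dibromo-4,5-dimethoxyphenyl)but-2-ynoate
Conditions: CuI (10 mol %), K2CO3, n-Bu4NI, MeCN, 40 °C
Reagents that add atoms: none
Why: Copper-catalysed alkynylation of a benzylic halide, in which the copper acetylide formed from 6 is alkylated at the sp3 C–Br bond (iodide exchange from n-Bu4NI speeds this up), the two aryl C–Br bonds are inert to copper at this temperature, and the weak heterogeneous base should limit propargyl-to-allenyl isomerisation of the skipped ynoate.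

Step 6
Reactants: 7 methyl 4-(2,3-dibromo-4,5-dimethoxyphenyl)but-2-ynoate; 8 2,3-dimethoxybuta-1,3-diene
Product: 9 methyl 2-(2,3-dibromo-4,5-dimethoxybenzyl)-4,5-dimethoxycyclohexa-1,4-diene-1-carboxylate
Conditions: 8 (3 equiv), BHT (cat.), PhMe, sealed tube, 150 °C
Reagents that add atoms: none
Why: A concerted, suprafacial, normal-electron-demand [4+2] cycloaddition joins the two termini of the electron-rich diene 8 to the two alkyne carbons of the ester-activated ynoate 7, making in one event the σ-bonds between carbons 2 and 3 and between carbons 1 and 6 of ring A. The closest known reaction type is the thermal Diels–Alder reaction of 2,3-dialkoxybuta-1,3-dienes with acetylenic esters, whose adducts are dehydrogenated to veratrole derivatives. Ring A is closed in cycloaddition mode as a six-membered carbocycle with both new bonds formed together, and the cyclohexa-1,4-diene that results contains no stereocentre, so no stereocontrol is required. Regioselectivity is not an issue because the diene is constitutionally symmetrical and both orientations give the same adduct. The selectivity that is needed is chemoselectivity: cycloaddition has to outrun prototropic isomerisation of the skipped ynoate to the allenoate and polymerisation of the diene, which base-free, metal-free conditions, excess diene and a radical inhibitor should secure, while the tetrasubstituted enoate of 9 is too hindered to take up a second diene. Both aryl bromides and all methyl ethers are spectators under these conditions.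

Step 7
Reactants: 9 methyl 2-(2,3-dibromo-4,5-dimethoxybenzyl)-4,5-dimethoxycyclohexa-1,4-diene-1-carboxylate
Product: 10 methyl 2-(2,3-dibromo-4,5-dimethoxybenzyl)-4,5-dimethoxybenzoate
Conditions: DDQ (1.1 equiv), PhMe, rt
Reagents that add atoms: none
Why: Oxidative aromatisation with DDQ, in which hydride abstraction from a doubly allylic ring CH2 next to an enol ether followed by proton loss gives the veratrole ring, a dehydrogenation driven by aromaticity that should be much faster than attack on the deactivated diarylmethane CH2.

Step 8
Reactants: 10 methyl 2-(2,3-dibromo-4,5-dimethoxybenzyl)-4,5-dimethoxybenzoate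
Product: 11 methyl 3-bromo-2-(2,3-dibromo-4,5-dimethoxybenzyl)-4,5-dimethoxybenzoate
Conditions: Br2 (1.05 equiv), AcOH, rt, dark
Reagents that add atoms: bromine, BrBr
Why: Electrophilic aromatic bromination, in which carbon 3 of ring A (ortho to the methoxy group on carbon 4, meta to the ester) should react first because its arenium ion carries the charge on methoxy-, alkyl- and hydrogen-bearing carbons only, whereas attack at carbon 6 of ring A places charge on the ester-bearing carbon 1 and attack at carbon 6 of ring B places it on the bromine-bearing carbon 3 of a ring deactivated by two bromines.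

Step 9
Reactants: 11 methyl 3-bromo-2-(2,3-dibromo-4,5-dimethoxybenzyl)-4,5-dimethoxybenzoate
Product: 12 [3-bromo-2-(2,3-dibromo-4,5-dimethoxybenzyl)-4,5-dimethoxyphenyl]methanol
Conditions: i-Bu2AlH (3 equiv), CH2Cl2, −78 to 0 °C
Reagents that add atoms: none
Why: i-Bu2AlH reduces the aryl ester through the aldehyde to the benzylic alcohol at low temperature and, as an electrophilic hydride donor, should not touch the three aryl bromides, which stronger nucleophilic hydrides could begin to reduce on warming.

Step 10
Reactants: 12 [3-bromo-2-(2,3-dibromo-4,5-dimethoxybenzyl)-4,5-dimethoxyphenyl]methanol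
Product: 14 3-bromo-4-(2,3-dibromo-4,5-dihydroxybenzyl)-5-(hydroxymethyl)benzene-1,2-diol (CNP0203154.0), via tetraphenolic benzylic bromide 13 (not isolated)
Conditions: BBr3 (8 equiv), CH2Cl2, −78 °C to rt; then H2O–acetone, rt, under argon
Reagents that add atoms: water, O; boron tribromide, BrB(Br)Br (its bromine is present only in 13 and is lost again on hydrolysis)
Why: BBr3 cleaves all four aryl methyl ethers by Lewis acid–base complexation and SN2 demethylation by bromide and at the same time turns the benzylic hydroxyl into bromide 13, which, being a para-hydroxybenzyl bromide (the hydroxyl on carbon 4 of ring A is para to the CH2Br-bearing carbon 1), should be solvolysed through its quinone methide when the borates are hydrolysed in dilute aqueous acetone, so that water delivers the CH2OH group of 14.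

Compound list
1 | 5-bromovanillin (3-bromo-4-hydroxy-5-methoxybenzaldehyde) | COc1cc(C=O)cc(Br)c1O | starting material
2 | 5,6-dibromovanillin (2,3-dibromo-4-hydroxy-5-methoxybenzaldehyde) | COc1cc(C=O)c(Br)c(Br)c1O | intermediate
3 | 2,3-dibromo-4,5-dimethoxybenzaldehyde | COc1cc(C=O)c(Br)c(Br)c1OC | intermediate
4 | (2,3-dibromo-4,5-dimethoxyphenyl)methanol | COc1cc(CO)c(Br)c(Br)c1OC | intermediate
5 | 2,3-dibromo-1-(bromomethyl)-4,5-dimethoxybenzene | COc1cc(CBr)c(Br)c(Br)c1OC | intermediate
6 | methyl propiolate | C#CC(=O)OC | starting material
7 | methyl 4-(2,3-dibromo-4,5-dimethoxyphenyl)but-2-ynoate | COC(=O)C#CCc1cc(OC)c(OC)c(Br)c1Br | intermediate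
8 | 2,3-dimethoxybuta-1,3-diene | C=C(OC)C(=C)OC | starting material
9 | methyl 2-(2,3-dibromo-4,5-dimethoxybenzyl)-4,5-dimethoxycyclohexa-1,4-diene-1-carboxylate | COC(=O)C1=C(Cc2cc(OC)c(OC)c(Br)c2Br)CC(OC)=C(OC)C1 | intermediate
10 | methyl 2-(2,3-dibromo-4,5-dimethoxybenzyl)-4,5-dimethoxybenzoate | COC(=O)c1cc(OC)c(OC)cc1Cc1cc(OC)c(OC)c(Br)c1Br | intermediate
11 | methyl 3-bromo-2-(2,3-dibromo-4,5-dimethoxybenzyl)-4,5-dimethoxybenzoate | COC(=O)c1cc(OC)c(OC)c(Br)c1Cc1cc(OC)c(OC)c(Br)c1Br | intermediate
12 | [3-bromo-2-(2,3-dibromo-4,5-dimethoxybenzyl)-4,5-dimethoxyphenyl]methanol | OCc1cc(OC)c(OC)c(Br)c1Cc1cc(OC)c(OC)c(Br)c1Br | intermediate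
13 | 3-bromo-5-(bromomethyl)-4-(2,3-dibromo-4,5-dihydroxybenzyl)benzene-1,2-diol | BrCc1cc(O)c(O)c(Br)c1Cc1cc(O)c(O)c(Br)c1Br | intermediate
14 | 3-bromo-4-(2,3-dibromo-4,5-dihydroxybenzyl)-5-(hydroxymethyl)benzene-1,2-diol | OCc1cc(O)c(O)c(Br)c1Cc1cc(O)c(O)c(Br)c1Br | target

Total step count: 10. Longest linear sequence: 10 steps (1 to 14).

Steps most likely to fail

Step 6. The cycloaddition of a β-alkylated, singly activated alkyne may be too slow at temperatures the partners tolerate, so that diene polymerisation and drift of the ynoate to its allene isomer take over. The fallback sets out from 7 and comes back at 9, and turns that drift into the route. Catalytic Et3N in CH2Cl2 at rt should isomerise 7 to racemic methyl 4-(2,3-dibromo-4,5-dimethoxyphenyl)buta-2,3-dienoate F1. The strained, ester-conjugated double bond of this allenoate is a far better dienophile and should add 8 in PhMe at 80–100 °C, anti to the aryl group. This would give methyl (Z)-2-(2,3-dibromo-4,5-dimethoxybenzylidene)-4,5-dimethoxycyclohex-4-ene-1-carboxylate F2 (racemic at the ester-bearing carbon), in which the same two bonds of ring A (carbon 2 to carbon 3 and carbon 1 to carbon 6) have been made. Catalytic DBU in THF at rt should then move the exocyclic double bond into conjugation with the ester through the dienolate, which gives 9. Any other double-bond isomer should be carried to 10 by DDQ as well.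

Step 8. Site selectivity may erode: bromination of ring B at its carbon 6, ipso attack at the diarylmethane carbon with C–C cleavage, or over-bromination. The fallback sets out from 7 and comes back at 11, and lets a free phenol direct the bromine. The cycloaddition is run with bought 2,3-bis(trimethylsilyloxy)buta-1,3-diene (C=C(O[Si](C)(C)C)C(=C)O[Si](C)(C)C) to give methyl 2-(2,3-dibromo-4,5-dimethoxybenzyl)-4,5-bis(trimethylsilyloxy)cyclohexa-1,4-diene-1-carboxylate F3. DDQ should aromatise it to methyl 2-(2,3-dibromo-4,5-dimethoxybenzyl)-4,5-bis(trimethylsilyloxy)benzoate F4. Dilute HCl in THF then frees methyl 2-(2,3-dibromo-4,5-dimethoxybenzyl)-4,5-dihydroxybenzoate F5. Its catechol ring is far more reactive than ring B, and one equivalent of Br2 in AcOH should brominate ortho to the hydroxyl on carbon 4 of ring A and meta to the ester, as in the bromination of protocatechuic esters. This gives methyl 3-bromo-2-(2,3-dibromo-4,5-dimethoxybenzyl)-4,5-dihydroxybenzoate F6. Double O-methylation (MeI, K2CO3, acetone, reflux) returns 11.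

Step 10. Ionisation of the benzylic position under acidic conditions may lead to intermolecular Friedel–Crafts alkylation or ether formation between molecules instead of clean hydrolysis. The fallback sets out from 12 and comes back at 14, and removes the benzylic leaving group before the demethylation. MnO2 in CH2Cl2 at rt should oxidise 12 to 3-bromo-2-(2,3-dibromo-4,5-dimethoxybenzyl)-4,5-dimethoxybenzaldehyde F7. BBr3 (CH2Cl2, −78 °C to rt) then cleaves the four methyl ethers without touching the aldehyde and gives 3-bromo-2-(2,3-dibromo-4,5-dihydroxybenzyl)-4,5-dihydroxybenzaldehyde F8. NaBH4 in EtOH at 0 °C with a neutral work-up reduces the aldehyde to 14 as the last, mild operation.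

Further compounds
F1 | step 6 | methyl 4-(2,3-dibromo-4,5-dimethoxyphenyl)buta-2,3-dienoate (racemic) | COC(=O)C=C=Cc1cc(OC)c(OC)c(Br)c1Br
F2 | step 6 | methyl (Z)-2-(2,3-dibromo-4,5-dimethoxybenzylidene)-4,5-dimethoxycyclohex-4-ene-1-carboxylate (racemic) | COC(=O)C1CC(OC)=C(OC)C/C1=C/c1cc(OC)c(OC)c(Br)c1Br
F3 | step 8 | methyl 2-(2,3-dibromo-4,5-dimethoxybenzyl)-4,5-bis(trimethylsilyloxy)cyclohexa-1,4-diene-1-carboxylate | COC(=O)C1=C(Cc2cc(OC)c(OC)c(Br)c2Br)CC(O[Si](C)(C)C)=C(O[Si](C)(C)C)C1
F4 | step 8 | methyl 2-(2,3-dibromo-4,5-dimethoxybenzyl)-4,5-bis(trimethylsilyloxy)benzoate | COC(=O)c1cc(O[Si](C)(C)C)c(O[Si](C)(C)C)cc1Cc1cc(OC)c(OC)c(Br)c1Br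
F5 | step 8 | methyl 2-(2,3-dibromo-4,5-dimethoxybenzyl)-4,5-dihydroxybenzoate | COC(=O)c1cc(O)c(O)cc1Cc1cc(OC)c(OC)c(Br)c1Br
F6 | step 8 | methyl 3-bromo-2-(2,3-dibromo-4,5-dimethoxybenzyl)-4,5-dihydroxybenzoate | COC(=O)c1cc(O)c(O)c(Br)c1Cc1cc(OC)c(OC)c(Br)c1Br
F7 | step 10 | 3-bromo-2-(2,3-dibromo-4,5-dimethoxybenzyl)-4,5-dimethoxybenzaldehyde | O=Cc1cc(OC)c(OC)c(Br)c1Cc1cc(OC)c(OC)c(Br)c1Br
F8 | step 10 | 3-bromo-2-(2,3-dibromo-4,5-dihydroxybenzyl)-4,5-dihydroxybenzaldehyde | O=Cc1cc(O)c(O)c(Br)c1Cc1cc(O)c(O)c(Br)c1Br
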